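**Assumption:** atoms are labelled with germacrane numbering (C1–C15, lactone = 12,8-olide) and the target is read as 3R,6R,7R,8S with 1(10)E and 4E double bonds; C6 is formally S in the iodo compounds 24–26 only because iodine raises the priority of C5, the geometry is that of the target.

## Retrosynthetic overview

1. The ten-membered ring is closed last at C3–C4 by a Ni/Cr-catalysed alkenyl iodide–aldehyde coupling, which sets C3 and leaves the 3-OH free.
2. The seco-aldehyde comes from a Cr-catalysed C6–C7 allylation of iodo-enal 21 with bromomethyl-butenolide 13; it sets C6 and C7 and installs the 6-O-isovalerate in the same step.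
3. Butenolide 13 comes from ring-closing metathesis of the 2-(bromomethyl)acrylate of allylic alcohol 9, itself from (S)-epichlorohydrin and an alkenyllithium made from pent-3-yn-1-ol.
4. Enal 21 comes from but-2-yne-1,4-diol by Pd hydrostannation (fixes the 4E geometry), OH differentiation, isovalerylation, iodination and oxidation.
5. Ring order: butenolide (RCM), then α-methylene-γ-lactone (allylic transposition in the coupling), then the ten-membered carbocycle.

## Route

Step 1
Reactants: 1 pent-3-yn-1-ol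
Product: 2 tert-butyl(dimethyl)(pent-3-yn-1-yloxy)silane
Conditions: TBSCl, imidazole, DMF, rt
Reagents that add atoms: tert-butyldimethylsilyl chloride, CC(C)(C)[Si](C)(C)Cl
Why: Standard silylation of a primary alcohol; the TBS ether survives the organometallic steps and is removed with fluoride in step 15.

Step 2
Reactants: 2 tert-butyl(dimethyl)(pent-3-yn-1-yloxy)silane
Product: 4 (E)-tert-butyl[(4-iodopent-3-en-1-yl)oxy]dimethylsilane, via alkenylzirconocene chloride 3 (not isolated)
Conditions: Cp2Zr(H)Cl (2.2 equiv), THF, 50 °C; then I2, 0 °C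
Reagents that add atoms: iodine, II
Why: Schwartz hydrozirconation adds H–Zr syn and, after equilibration with excess reagent, places Zr on the methyl-bearing carbon; iodinolysis with retention gives the E iodide that becomes the 1(10)E alkene.

Step 3
Reactants: 4 (E)-tert-butyl[(4-iodopent-3-en-1-yl)oxy]dimethylsilane; 5 (S)-epichlorohydrin
Product: 7 (2S,4E)-7-[(tert-butyldimethylsilyl)oxy]-1-chloro-4-methylhept-4-en-2-ol, via alkenyllithium 6 (not isolated)
Conditions: t-BuLi (2.05 equiv), Et2O, −78 °C; then BF3·OEt2, 5, −78 °C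
Reagents that add atoms: none
Why: Iodine–lithium exchange with retention followed by BF3-assisted SN2 opening at the unsubstituted epoxide carbon; the stereocentre of 5 is untouched and becomes C8 (S).

Step 4
Reactants: 7 (2S,4E)-7-[(tert-butyldimethylsilyl)oxy]-1-chloro-4-methylhept-4-en-2-ol
Product: 9 (3S,5E)-8-[(tert-butyldimethylsilyl)oxy]-5-methylocta-1,5-dien-3-ol, via terminal epoxide 8 (not isolated)
Conditions: Me3S+ I− (4 equiv), n-BuLi (3.8 equiv), THF, −10 °C → rt
Reagents that add atoms: trimethylsulfonium iodide, C[S+](C)C.[I-]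
Why: The ylide closes the chlorohydrin to the epoxide, then opens it at CH2 and eliminates Me2S (sulfonium ylide one-carbon homologation of an epoxide to an allylic alcohol), leaving the carbinol centre untouched.

Step 5
Reactants: 10 2-(bromomethyl)acrylic acid
Product: 11 2-(bromomethyl)acryloyl chloride
Conditions: (COCl)2, DMF (cat.), CH2Cl2, 0 °C → rt; distil
Reagents that add atoms: oxalyl chloride, ClC(=O)C(=O)Cl
Why: Vilsmeier-type acid chloride formation under neutral conditions keeps the allylic bromide intact.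

Step 6
Reactants: 9 (3S,5E)-8-[(tert-butyldimethylsilyl)oxy]-5-methylocta-1,5-dien-3-ol; 11 2-(bromomethyl)acryloyl chloride
Product: 12 (3S,5E)-8-[(tert-butyldimethylsilyl)oxy]-5-methylocta-1,5-dien-3-yl 2-(bromomethyl)acrylate
Conditions: 2,6-lutidine, CH2Cl2, −20 → 0 °C
Reagents that add atoms: none
Why: O-acylation with an acid chloride and a hindered, weakly nucleophilic base avoids SN2′ attack of an amine on the bromomethyl acrylate; no bond to the stereocentre is broken.

Step 7
Reactants: 12 (3S,5E)-8-[(tert-butyldimethylsilyl)oxy]-5-methylocta-1,5-dien-3-yl 2-(bromomethyl)acrylate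
Product: 13 (5S)-3-(bromomethyl)-5-[(2E)-5-[(tert-butyldimethylsilyl)oxy]-2-methylpent-2-en-1-yl]furan-2(5H)-one
Conditions: Hoveyda–Grubbs II (5 mol %), toluene (5 mM), 80 °C, N2 sparge
Reagents that add atoms: none
Why: Ring-closing metathesis of an allyl 2-substituted acrylate to an α-substituted butenolide is favoured by five-ring formation and ethylene loss; the trisubstituted alkene is a spectator.

Step 8
Reactants: 14 but-2-yne-1,4-diol
Product: 15 (E)-2-(tributylstannyl)but-2-ene-1,4-diol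
Conditions: Bu3SnH, PdCl2(PPh3)2 (1 mol %), THF, rt
Reagents that add atoms: tributyltin hydride, CCCC[SnH](CCCC)CCCC
Why: Pd-catalysed hydrostannation is a syn addition, so the two CH2OH groups end up cis, which is the C15/C6 relationship of the 4E alkene.

Step 9
Reactants: 15 (E)-2-(tributylstannyl)but-2-ene-1,4-diol
Product: 16 (E)-4-[(tert-butyldimethylsilyl)oxy]-2-(tributylstannyl)but-2-en-1-ol
Conditions: TBSCl (1.0 equiv), imidazole, CH2Cl2, −20 °C
Reagents that add atoms: tert-butyldimethylsilyl chloride, CC(C)(C)[Si](C)(C)Cl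
Why: The CH2OH geminal to the bulky Bu3Sn group is shielded, so mono-silylation goes to the distal hydroxyl (the future C6 oxygen).

Step 10
Reactants: 16 (E)-4-[(tert-butyldimethylsilyl)oxy]-2-(tributylstannyl)but-2-en-1-ol; 17 3-methylbutanoyl chloride
Product: 18 (E)-4-[(tert-butyldimethylsilyl)oxy]-2-(tributylstannyl)but-2-en-1-yl 3-methylbutanoate
Conditions: pyridine, DMAP (cat.), CH2Cl2, 0 °C
Reagents that add atoms: none
Why: Base-buffered acylation of the remaining primary alcohol installs the C15 isovalerate without protodestannylation.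

Step 11
Reactants: 18 (E)-4-[(tert-butyldimethylsilyl)oxy]-2-(tributylstannyl)but-2-en-1-yl 3-methylbutanoate
Product: 19 (E)-4-[(tert-butyldimethylsilyl)oxy]-2-iodobut-2-en-1-yl 3-methylbutanoate
Conditions: I2 (1.05 equiv), CH2Cl2, 0 °C
Reagents that add atoms: iodine, II
Why: Iododestannylation proceeds with retention, so iodine sits trans to the future C6 carbon.

Step 12
Reactants: 19 (E)-4-[(tert-butyldimethylsilyl)oxy]-2-iodobut-2-en-1-yl 3-methylbutanoate
Product: 20 (E)-4-hydroxy-2-iodobut-2-en-1-yl 3-methylbutanoate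
Conditions: HF·pyridine, pyridine/THF, 0 °C → rt
Reagents that add atoms: none
Why: Fluoride cleaves the primary silyl ether under buffered conditions that leave the ester and alkenyl iodide alone.

Step 13
Reactants: 20 (E)-4-hydroxy-2-iodobut-2-en-1-yl 3-methylbutanoate
Product: 21 (E)-2-iodo-4-oxobut-2-en-1-yl 3-methylbutanoate
Conditions: Dess–Martin periodinane, NaHCO3, CH2Cl2, 0 °C, dark; used at once
Reagents that add atoms: none
Why: Buffered Dess–Martin oxidation of the allylic alcohol gives the β-iodo enal without acid or nucleophiles that would scramble the double bond.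

Step 14
Reactants: 13 (5S)-3-(bromomethyl)-5-[(2E)-5-[(tert-butyldimethylsilyl)oxy]-2-methylpent-2-en-1-yl]furan-2(5H)-one; 21 (E)-2-iodo-4-oxobut-2-en-1-yl 3-methylbutanoate; 17 3-methylbutanoyl chloride
Product: 24 (1S,2E)-1-[(2S,3R)-2-[(2E)-5-[(tert-butyldimethylsilyl)oxy]-2-methylpent-2-en-1-yl]-4-methylidene-5-oxooxolan-3-yl]-3-iodobut-2-ene-1,4-diyl bis(3-methylbutanoate), via allylchromium(III) species 22 (not isolated), via chromium(III) alkoxide 23 (not isolated)
Conditions: CrCl2 (15 mol %, Ni-free), Mn powder (2 equiv), 17 (1.3 equiv, syringe pump), THF, 0 °C → rt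
Reagents that add atoms: none
Why: Proposed new method: a Cr-catalysed Nozaki–Hiyama allylation in which the acyl chloride replaces TMSCl as the turnover reagent, so that Cr(II) inserts into the allylic bromide, the ring-locked (E-type) allylchromium adds through a closed chair transition state at the butenolide β-carbon on the face anti to the C8 side chain (trans lactone at C7, anti relationship at C6), and the Cr(III) alkoxide is acylated by 17 to give the 6-isovalerate and CrCl3, which Mn reduces back to Cr(II), the acylation also stopping translactonisation of the alkoxide; the closest known reactions are the Cr-catalysed allylation with TMSCl/Mn turnover and the Zn Barbier reactions of 3-(bromomethyl)butenolides.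

Step 15
Reactants: 24 (1S,2E)-1-[(2S,3R)-2-[(2E)-5-[(tert-butyldimethylsilyl)oxy]-2-methylpent-2-en-1-yl]-4-methylidene-5-oxooxolan-3-yl]-3-iodobut-2-ene-1,4-diyl bis(3-methylbutanoate)
Product: 25 (1S,2E)-1-[(2S,3R)-2-[(2E)-5-hydroxy-2-methylpent-2-en-1-yl]-4-methylidene-5-oxooxolan-3-yl]-3-iodobut-2-ene-1,4-diyl bis(3-methylbutanoate)
Conditions: HF·pyridine, pyridine/THF, 0 °C
Reagents that add atoms: none
Why: Buffered fluoride removes the primary TBS ether without touching the esters, the α-methylene lactone or the alkenyl iodide.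

Step 16
Reactants: 25 (1S,2E)-1-[(2S,3R)-2-[(2E)-5-hydroxy-2-methylpent-2-en-1-yl]-4-methylidene-5-oxooxolan-3-yl]-3-iodobut-2-ene-1,4-diyl bis(3-methylbutanoate)
Product: 26 (1S,2E)-3-iodo-1-[(2S,3R)-4-methylidene-2-[(2E)-2-methyl-5-oxopent-2-en-1-yl]-5-oxooxolan-3-yl]but-2-ene-1,4-diyl bis(3-methylbutanoate)
Conditions: Dess–Martin periodinane, NaHCO3, CH2Cl2, 0 °C; used crude
Reagents that add atoms: none
Why: Neutral Dess–Martin oxidation gives the β,γ-unsaturated aldehyde without moving the C1=C10 double bond into conjugation.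

Step 17
Reactants: 26 (1S,2E)-3-iodo-1-[(2S,3R)-4-methylidene-2-[(2E)-2-methyl-5-oxopent-2-en-1-yl]-5-oxooxolan-3-yl]but-2-ene-1,4-diyl bis(3-methylbutanoate)
Product: 29 (3R,6R,7R,8S)-3-hydroxy-6,15-bis(3-methylbutanoyloxy)germacra-1(10)E,4E,11(13)-trien-12,8-olide, via alkenylchromium(III) species 27 (not isolated), via zirconocene alkoxide 28 (not isolated)
Conditions: NiCl2·(2,9-dimethylphenanthroline) (5 mol %), CrCl2 (20 mol %), chiral oxazoline–sulfonamide ligand (22 mol %, enantiomer that gives 3R), proton sponge (22 mol %), Mn, Cp2ZrCl2, LiCl, MeCN (2 mM), rt; aq. work-up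
Reagents that add atoms: none
Why: Ni/Cr-catalysed Nozaki–Hiyama–Kishi macrocyclisation in which Ni(0) inserts into the alkenyl iodide with retention of the 4E geometry, the alkenyl group passes to Cr(III) and adds 1,2 to the aldehyde with the chiral Cr complex selecting the face that gives 3R, while the C–metal bond, being trans to C6, cannot reach the lactone methylene.

## Compound list

1 | pent-3-yn-1-ol | CC#CCCO | starting material
2 | tert-butyl(dimethyl)(pent-3-yn-1-yloxy)silane | CC#CCCO[Si](C)(C)C(C)(C)C | intermediate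
3 | (E)-alkenylzirconocene chloride from 2 (Cp drawn η1) | C/C(=C\CCO[Si](C)(C)C(C)(C)C)[Zr](Cl)(C1C=CC=C1)C1C=CC=C1 | intermediate
4 | (E)-tert-butyl[(4-iodopent-3-en-1-yl)oxy]dimethylsilane | C/C(I)=C\CCO[Si](C)(C)C(C)(C)C | intermediate
5 | (S)-epichlorohydrin | ClC[C@@H]1CO1 | starting material
6 | (Z)-5-[(tert-butyldimethylsilyl)oxy]pent-2-en-2-yllithium | C/C([Li])=C\CCO[Si](C)(C)C(C)(C)C | intermediate
7 | (2S,4E)-7-[(tert-butyldimethylsilyl)oxy]-1-chloro-4-methylhept-4-en-2-ol | ClC[C@@H](O)C/C(C)=C/CCO[Si](C)(C)C(C)(C)C | intermediate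
8 | (S)-2-[(2E)-5-[(tert-butyldimethylsilyl)oxy]-2-methylpent-2-en-1-yl]oxirane | O1C[C@@H]1C/C(C)=C/CCO[Si](C)(C)C(C)(C)C | intermediate
9 | (3S,5E)-8-[(tert-butyldimethylsilyl)oxy]-5-methylocta-1,5-dien-3-ol | C=C[C@@H](O)C/C(C)=C/CCO[Si](C)(C)C(C)(C)C | intermediate
10 | 2-(bromomethyl)acrylic acid | C=C(CBr)C(=O)O | starting material
11 | 2-(bromomethyl)acryloyl chloride | C=C(CBr)C(=O)Cl | intermediate
12 | (3S,5E)-8-[(tert-butyldimethylsilyl)oxy]-5-methylocta-1,5-dien-3-yl 2-(bromomethyl)acrylate | C=C[C@@H](OC(=O)C(=C)CBr)C/C(C)=C/CCO[Si](C)(C)C(C)(C)C | intermediate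
13 | (5S)-3-(bromomethyl)-5-[(2E)-5-[(tert-butyldimethylsilyl)oxy]-2-methylpent-2-en-1-yl]furan-2(5H)-one | BrCC1=C[C@H](C/C(C)=C/CCO[Si](C)(C)C(C)(C)C)OC1=O | intermediate
14 | but-2-yne-1,4-diol | OCC#CCO | starting material
15 | (E)-2-(tributylstannyl)but-2-ene-1,4-diol | OC/C=C(\CO)[Sn](CCCC)(CCCC)CCCC | intermediate
16 | (E)-4-[(tert-butyldimethylsilyl)oxy]-2-(tributylstannyl)but-2-en-1-ol | OC/C(=C\CO[Si](C)(C)C(C)(C)C)[Sn](CCCC)(CCCC)CCCC | intermediate
17 | 3-methylbutanoyl chloride (isovaleryl chloride) | CC(C)CC(=O)Cl | starting material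
18 | (E)-4-[(tert-butyldimethylsilyl)oxy]-2-(tributylstannyl)but-2-en-1-yl 3-methylbutanoate | CC(C)CC(=O)OC/C(=C\CO[Si](C)(C)C(C)(C)C)[Sn](CCCC)(CCCC)CCCC | intermediate
19 | (E)-4-[(tert-butyldimethylsilyl)oxy]-2-iodobut-2-en-1-yl 3-methylbutanoate | CC(C)CC(=O)OC/C(I)=C\CO[Si](C)(C)C(C)(C)C | intermediate
20 | (E)-4-hydroxy-2-iodobut-2-en-1-yl 3-methylbutanoate | CC(C)CC(=O)OC/C(I)=C\CO | intermediate
21 | (E)-2-iodo-4-oxobut-2-en-1-yl 3-methylbutanoate | CC(C)CC(=O)OC/C(I)=C\C=O | intermediate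
22 | allylchromium(III) dichloride from 13 (solvent ligands omitted) | Cl[Cr](Cl)CC1=C[C@H](C/C(C)=C/CCO[Si](C)(C)C(C)(C)C)OC1=O | intermediate
23 | chromium(III) alkoxide of the C6 carbinol (C6–O–CrCl2; otherwise as 24) | C=C1C(=O)O[C@@H](C/C(C)=C/CCO[Si](C)(C)C(C)(C)C)[C@@H]1[C@H](O[Cr](Cl)Cl)/C=C(/I)COC(=O)CC(C)C | intermediate
24 | (1S,2E)-1-[(2S,3R)-2-[(2E)-5-[(tert-butyldimethylsilyl)oxy]-2-methylpent-2-en-1-yl]-4-methylidene-5-oxooxolan-3-yl]-3-iodobut-2-ene-1,4-diyl bis(3-methylbutanoate) | C=C1C(=O)O[C@@H](C/C(C)=C/CCO[Si](C)(C)C(C)(C)C)[C@@H]1[C@H](OC(=O)CC(C)C)/C=C(/I)COC(=O)CC(C)C | intermediate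
25 | (1S,2E)-1-[(2S,3R)-2-[(2E)-5-hydroxy-2-methylpent-2-en-1-yl]-4-methylidene-5-oxooxolan-3-yl]-3-iodobut-2-ene-1,4-diyl bis(3-methylbutanoate) | C=C1C(=O)O[C@@H](C/C(C)=C/CCO)[C@@H]1[C@H](OC(=O)CC(C)C)/C=C(/I)COC(=O)CC(C)C | intermediate
26 | (1S,2E)-3-iodo-1-[(2S,3R)-4-methylidene-2-[(2E)-2-methyl-5-oxopent-2-en-1-yl]-5-oxooxolan-3-yl]but-2-ene-1,4-diyl bis(3-methylbutanoate) | C=C1C(=O)O[C@@H](C/C(C)=C/CC=O)[C@@H]1[C@H](OC(=O)CC(C)C)/C=C(/I)COC(=O)CC(C)C | intermediate
27 | alkenylchromium(III) dichloride from 26 (Cr in place of I) | C=C1C(=O)O[C@@H](C/C(C)=C/CC=O)[C@@H]1[C@H](OC(=O)CC(C)C)/C=C(/[Cr](Cl)Cl)COC(=O)CC(C)C | intermediate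
28 | zirconocene chloride 3-alkoxide of 29 (Cp drawn η1) | C=C1C(=O)O[C@H]2C/C(C)=C/C[C@@H](O[Zr](Cl)(C3C=CC=C3)C3C=CC=C3)/C(COC(=O)CC(C)C)=C/[C@@H](OC(=O)CC(C)C)[C@H]12 | intermediate
29 | (3R,6R,7R,8S)-3-hydroxy-6,15-bis(3-methylbutanoyloxy)germacra-1(10)E,4E,11(13)-trien-12,8-olide (CNP0317194.1) | C=C1C(=O)O[C@H]2C/C(C)=C/C[C@@H](O)/C(COC(=O)CC(C)C)=C/[C@@H](OC(=O)CC(C)C)[C@H]12 | target

## Step count and risks

Total step count: 17.
Longest linear sequence: 10 steps (1–4, 6, 7, 14–17 from pent-3-yn-1-ol; equally 8–17 from but-2-yne-1,4-diol).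

**Step 14 (proposed new step).** The acyl chloride may be attacked by the allylchromium, or may fail to turn over the Cr(III) alkoxide. The fallback uses known chemistry and sets out from 13 and 21. A stoichiometric zinc Barbier reaction (Zn dust, THF/sat. aq. NH4Cl, 0 °C → rt), the established way to add 3-(bromomethyl)butenolides to aldehydes through the same closed transition state, gives the free C6 alcohol (1S,2E)-4-hydroxy-4-[(2S,3S)-2-[(2E)-5-[(tert-butyldimethylsilyl)oxy]-2-methylpent-2-en-1-yl]-4-methylidene-5-oxooxolan-3-yl]-2-iodobut-2-en-1-yl 3-methylbutanoate F1, protonated as it forms. F1 is then esterified in a separate operation with 17 (pyridine, DMAP cat., CH2Cl2, 0 °C), and the route is rejoined at 24.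

**Step 17.** Closure of the strained E,E-cyclodecadiene may be slow, and the C3 selectivity may be poor. The fallback sets out from 26 and moves C3 stereocontrol from the C–C bond formation to a ketone reduction. A classical achiral ring closure (CrCl2 6 equiv, NiCl2 1 mol %, DMSO/THF, 2 mM) gives 29 together with its C3 epimer, (3S,6R,7R,8S)-3-hydroxy-6,15-bis(3-methylbutanoyloxy)germacra-1(10)E,4E,11(13)-trien-12,8-olide F5. The mixture is oxidised (Dess–Martin periodinane, NaHCO3) to the single dienone (6R,7R,8S)-6,15-bis(3-methylbutanoyloxy)-3-oxogermacra-1(10)E,4E,11(13)-trien-12,8-olide F6. Reduction of F6 with (S)-Me-CBS and catecholborane at −78 °C, the alkenyl side acting as the large group, returns to the route at 29.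

**Step 13.** The β-iodo enal 21 can lose its double-bond geometry by addition–elimination or decompose before it is coupled. The fallback sets out from 18 and postpones the iodination until after the coupling. Desilylation (TBAF/AcOH, THF, 0 °C) gives (E)-4-hydroxy-2-(tributylstannyl)but-2-en-1-yl 3-methylbutanoate F2. MnO2 in CH2Cl2 gives the configurationally robust stannyl enal (E)-4-oxo-2-(tributylstannyl)but-2-en-1-yl 3-methylbutanoate F3. Coupling of F3 with 13 and 17 as in step 14 gives the stannane analogue of 24, (1S,2E)-1-[(2S,3R)-2-[(2E)-5-[(tert-butyldimethylsilyl)oxy]-2-methylpent-2-en-1-yl]-4-methylidene-5-oxooxolan-3-yl]-3-(tributylstannyl)but-2-ene-1,4-diyl bis(3-methylbutanoate) F4. Iododestannylation of F4 (I2, CH2Cl2, 0 °C) rejoins the route at 24.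

Further compounds
F1 | step 14 | (1S,2E)-4-hydroxy-4-[(2S,3S)-2-[(2E)-5-[(tert-butyldimethylsilyl)oxy]-2-methylpent-2-en-1-yl]-4-methylidene-5-oxooxolan-3-yl]-2-iodobut-2-en-1-yl 3-methylbutanoate | C=C1C(=O)O[C@@H](C/C(C)=C/CCO[Si](C)(C)C(C)(C)C)[C@@H]1[C@H](O)/C=C(/I)COC(=O)CC(C)C
F2 | step 13 | (E)-4-hydroxy-2-(tributylstannyl)but-2-en-1-yl 3-methylbutanoate | CC(C)CC(=O)OC/C(=C\CO)[Sn](CCCC)(CCCC)CCCC
F3 | step 13 | (E)-4-oxo-2-(tributylstannyl)but-2-en-1-yl 3-methylbutanoate | CC(C)CC(=O)OC/C(=C\C=O)[Sn](CCCC)(CCCC)CCCC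
F4 | step 13 | (1S,2E)-1-[(2S,3R)-2-[(2E)-5-[(tert-butyldimethylsilyl)oxy]-2-methylpent-2-en-1-yl]-4-methylidene-5-oxooxolan-3-yl]-3-(tributylstannyl)but-2-ene-1,4-diyl bis(3-methylbutanoate) | C=C1C(=O)O[C@@H](C/C(C)=C/CCO[Si](C)(C)C(C)(C)C)[C@@H]1[C@H](OC(=O)CC(C)C)/C=C(/[Sn](CCCC)(CCCC)CCCC)COC(=O)CC(C)C
F5 | step 17 | (3S,6R,7R,8S)-3-hydroxy-6,15-bis(3-methylbutanoyloxy)germacra-1(10)E,4E,11(13)-trien-12,8-olide | C=C1C(=O)O[C@H]2C/C(C)=C/C[C@H](O)/C(COC(=O)CC(C)C)=C/[C@@H](OC(=O)CC(C)C)[C@H]12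
F6 | step 17 | (6R,7R,8S)-6,15-bis(3-methylbutanoyloxy)-3-oxogermacra-1(10)E,4E,11(13)-trien-12,8-olide | C=C1C(=O)O[C@H]2C/C(C)=C/CC(=O)/C(COC(=O)CC(C)C)=C/[C@@H](OC(=O)CC(C)C)[C@H]12
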